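**Retrosynthetic overview**
1. The C5–OH goes on last. Disconnect C5–O of 7 to give 7,8,2',4'-tetramethoxyflavone 5 (C4=O-directed peri C–H borylation, then B→O oxidation in the same flask).
2. γ-Pyrone ring: disconnect O1–C2 of 5 to give 2'-hydroxychalcone 3 (oxa-Michael closure, then dehydrogenation).
3. Chalcone 3 comes from a Claisen–Schmidt union of acetophenone 1 and aldehyde 2.
4. Ring order: both benzene rings are bought, and the pyrone is the only ring made (step 2). Only one phenol OH is present at ring closure, so the 7,8- versus 6,7-dimethoxy ambiguity of 2,6-dihydroxy ketones never arises.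

Assumption: the target is a planar, achiral flavone with no stereocentre, so no enantiocontrol is needed. The E-alkene of 3 and the racemic centre of 4 are both erased in step 2.

**Step 1**
Reactants: 1 2'-hydroxy-3',4'-dimethoxyacetophenone; 2 2,4-dimethoxybenzaldehyde
Product: 3 (E)-1-(2-hydroxy-3,4-dimethoxyphenyl)-3-(2,4-dimethoxyphenyl)prop-2-en-1-one
Conditions: KOH (3 equiv, 50% aq), EtOH, rt, 36 h; then 2 M HCl
Reagents that add atoms: none
Why: Claisen–Schmidt aldol condensation, in which the methyl ketone enolate adds to the non-enolisable aldehyde and E1cB loss of water gives the conjugated E-chalcone, which crystallises on acidification.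

**Step 2**
Reactants: 3 (E)-1-(2-hydroxy-3,4-dimethoxyphenyl)-3-(2,4-dimethoxyphenyl)prop-2-en-1-one
Product: 5 7,8,2',4'-tetramethoxyflavone, via flavanone 4 (not isolated)
Conditions: I2 (10 mol %), DMSO, 130 °C, 2 h
Reagents that add atoms: none
Why: I2–DMSO oxidative cyclisation of a 2'-hydroxychalcone, in which the single phenol oxygen closes O1–C2 by 6-endo oxa-Michael addition to give 4 and catalytic iodine dehydrogenates C2–C3 while DMSO re-oxidises the HI, so only the 7,8-dimethoxy regioisomer can form.

**Step 3**
Reactants: 5 7,8,2',4'-tetramethoxyflavone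
Product: 7 5-hydroxy-2',4',7,8-tetramethoxyflavone, via C5-boronate 6 (not isolated)
Conditions: [Ir(OMe)(cod)]2 (3 mol %), P[3,5-(CF3)2C6H3]3 (12 mol %), B2pin2 (1.2 equiv), CPME, 100 °C, 16 h; then NaBO3·4H2O (4 equiv), THF/H2O, rt, 2 h
Reagents that add atoms: sodium perborate, [Na+].[O-]OB=O (the C5 oxygen); bis(pinacolato)diboron, CC1(C)OB(OC1(C)C)B1OC(C)(C)C(C)(C)O1 (the boron of intermediate 6 only)
Why: Proposed new method: chromone-carbonyl-directed peri C5–H borylation with in-flask B→O oxidation, in which the electron-poor monodentate phosphine gives a coordinatively unsaturated L·Ir(Bpin)3 species that keeps a site free for the unusually Lewis-basic, non-enolisable γ-pyrone C4=O, whose in-plane lone pair holds Ir over C5–H so that C–H cleavage runs through a five-membered iridacycle and C–B reductive elimination gives 6, while every other aryl C–H (C6, C3', C5', C6') lies ortho to a substituent and is slow in the sterically governed undirected pathway, and perborate then makes the C5–O bond by 1,2-aryl shift from boron to oxygen without an oxidant strong enough to attack the two electron-rich rings; the closest known reaction types are ester- and aryl-ketone-directed Ir-catalysed ortho C–H borylation, one-pot arene C–H borylation/oxidation to phenols, and Ru/Rh/Ir C5–H functionalisation of chromones, but to my knowledge C5 borylation of a flavone has not been shown.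

**Compound list**
1 | 2'-hydroxy-3',4'-dimethoxyacetophenone | CC(=O)c1ccc(OC)c(OC)c1O | starting material
2 | 2,4-dimethoxybenzaldehyde | COc1ccc(C=O)c(OC)c1 | starting material
3 | (E)-1-(2-hydroxy-3,4-dimethoxyphenyl)-3-(2,4-dimethoxyphenyl)prop-2-en-1-one | COc1ccc(/C=C/C(=O)c2ccc(OC)c(OC)c2O)c(OC)c1 | intermediate
4 | 7,8,2',4'-tetramethoxyflavanone (racemic 2-(2,4-dimethoxyphenyl)-7,8-dimethoxychroman-4-one) | COc1ccc(C2CC(=O)c3ccc(OC)c(OC)c3O2)c(OC)c1 | intermediate
5 | 7,8,2',4'-tetramethoxyflavone | COc1ccc(-c2cc(=O)c3ccc(OC)c(OC)c3o2)c(OC)c1 | intermediate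
6 | 7,8,2',4'-tetramethoxy-5-(4,4,5,5-tetramethyl-1,3,2-dioxaborolan-2-yl)flavone | COc1ccc(-c2cc(=O)c3c(B4OC(C)(C)C(C)(C)O4)cc(OC)c(OC)c3o2)c(OC)c1 | intermediate
7 | 5-hydroxy-2',4',7,8-tetramethoxyflavone | COc1ccc(-c2cc(=O)c3c(O)cc(OC)c(OC)c3o2)c(OC)c1 | target

**Total step count:** 3. **Longest linear sequence:** 3.

**Steps most likely to fail**

Step 3 (the new step) is the most likely to fail. The pyrone carbonyl may direct too weakly, the boron hydride co-product may reduce the enone, or the B ring may be borylated instead. The fallback uses only known chemistry and carries the C5 oxygen from the start. It sets out from aldehyde 2 and comes back at target 7.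
- Commercial 1,2,3,5-tetramethoxybenzene (COc1cc(OC)c(OC)c(OC)c1) is acetylated with AcCl/AlCl3 in Et2O. This also cleaves the flanked ortho methyl ether and gives 2'-hydroxy-3',4',6'-trimethoxyacetophenone F1.
- Claisen–Schmidt condensation of this ketone with 2 (KOH, EtOH) gives (E)-1-(2-hydroxy-3,4,6-trimethoxyphenyl)-3-(2,4-dimethoxyphenyl)prop-2-en-1-one F2.
- I2/DMSO at 130 °C gives 5,7,8,2',4'-pentamethoxyflavone F3.
- BCl3 (CH2Cl2, −78 to 0 °C) chelates to C4=O and removes only the peri 5-O-methyl group to give 7. These conditions are too mild for Wessely–Moser isomerisation.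

Step 2 is the second risk. I2/DMSO can iodinate the very electron-rich 2,4-dimethoxyphenyl ring, or the reaction can stall at the flavanone. The fallback sets out from chalcone 3 and comes back at flavone 5. It separates ring closure from oxidation and uses no halogen. NaOAc in refluxing EtOH isomerises 3 to flavanone 4, which is isolated. DDQ in refluxing dioxane then dehydrogenates it by hydride abstraction to 5. No compound outside the list is made.

Step 1 is the third risk. The aldehyde is deactivated by two donor methoxy groups, so the condensation can be slow and incomplete. The fallback sets out from acetophenone 1, comes back at flavone 5 and bypasses the chalcone by a Baker–Venkataraman sequence.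
- Compound 1 is O-acylated with commercial 2,4-dimethoxybenzoyl chloride (COc1ccc(C(=O)Cl)c(OC)c1) in pyridine to give 6-acetyl-2,3-dimethoxyphenyl 2,4-dimethoxybenzoate F4.
- KOH in pyridine at 50 °C causes the acyl shift to 1-(2-hydroxy-3,4-dimethoxyphenyl)-3-(2,4-dimethoxyphenyl)propane-1,3-dione F5.
- Catalytic H2SO4 in AcOH at 100 °C cyclodehydrates this diketone to 5.

**Further compounds**
F1 | step 3 | 2'-hydroxy-3',4',6'-trimethoxyacetophenone | CC(=O)c1c(O)c(OC)c(OC)cc1OC
F2 | step 3 | (E)-1-(2-hydroxy-3,4,6-trimethoxyphenyl)-3-(2,4-dimethoxyphenyl)prop-2-en-1-one | COc1ccc(/C=C/C(=O)c2c(O)c(OC)c(OC)cc2OC)c(OC)c1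
F3 | step 3 | 5,7,8,2',4'-pentamethoxyflavone | COc1ccc(-c2cc(=O)c3c(OC)cc(OC)c(OC)c3o2)c(OC)c1
F0 | step 2 | none | none
F4 | step 1 | 6-acetyl-2,3-dimethoxyphenyl 2,4-dimethoxybenzoate | COc1ccc(C(=O)Oc2c(C(C)=O)ccc(OC)c2OC)c(OC)c1
F5 | step 1 | 1-(2-hydroxy-3,4-dimethoxyphenyl)-3-(2,4-dimethoxyphenyl)propane-1,3-dione | COc1ccc(C(=O)CC(=O)c2ccc(OC)c(OC)c2O)c(OC)c1
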